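**Retrosynthetic overview**
- The ten-membered carbocycle is closed last by an intramolecular Nozaki–Hiyama–Kishi coupling (C1–C2) of an alkenyl iodide onto an aldehyde; a final desilylation gives the target.
- The seco compound comes from a late indium Barbier allylation (C6–C7) joining a west enal (C2–C6, C15) with an east allylic bromide (C7–C14, C1). The adduct's six-membered lactone then migrates to the trans α-methylene γ-lactone.
- East: the six-membered lactone bromide is made by ring-closing metathesis of a 2-(bromomethyl)acrylate ester; C9 comes from a chelation-controlled iodo-aldol of methyl propiolate, C8 from (S)-but-3-ene-1,2-diol.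
- West: but-2-yne-1,4-diol; trans-hydroalumination/iodination fixes the C4=C5 geometry, Suzuki vinylation and hydroboration add C3–C2.
- Ring order: six-membered lactone (metathesis), five-membered lactone (acyl migration), ten-membered carbocycle (chromium coupling).

Assumption: locants C1–C15 are the germacrane locants of the target (ring C1–C10, lactone carbons C11–C13 with C12 the carbonyl, ester carbon C14 on C10, CH2O carbon C15 on C4); the target is (1(10)E,4E,2S,6R,7S,8S,9S).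

**West fragment**

Step 1
Reactants: 1 but-2-yne-1,4-diol
Product: 2 4-[(tert-butyldiphenylsilyl)oxy]but-2-yn-1-ol
Conditions: TBDPSCl (0.3 equiv), imidazole, DMF, 0 °C to rt
Reagents that add atoms: tert-butyl(chloro)diphenylsilane, CC(C)(C)[Si](Cl)(c1ccccc1)c1ccccc1
Why: Statistical monosilylation (silyl ether formation) of the symmetric diol used in excess leaves one propargylic hydroxyl to direct step 2.

Step 2
Reactants: 2 4-[(tert-butyldiphenylsilyl)oxy]but-2-yn-1-ol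
Product: 4 (2Z)-4-[(tert-butyldiphenylsilyl)oxy]-3-iodobut-2-en-1-ol, via cyclic alkenylalanate 3 (not isolated)
Conditions: NaAlH2(OCH2CH2OMe)2, THF, 0 °C; then I2, −78 °C
Reagents that add atoms: iodine, II
Why: Hydroxyl-directed trans-hydroalumination puts hydride on the proximal and aluminium on the distal alkyne carbon inside a five-membered alanate, and iodinolysis with retention gives only the Z iodide, which fixes the C4=C5 geometry.

Step 3
Reactants: 4 (2Z)-4-[(tert-butyldiphenylsilyl)oxy]-3-iodobut-2-en-1-ol; 5 potassium vinyltrifluoroborate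
Product: 6 (2E)-3-{[(tert-butyldiphenylsilyl)oxy]methyl}penta-2,4-dien-1-ol
Conditions: PdCl2(dppf) (5 mol%), Cs2CO3, THF/H2O (9:1), 65 °C
Reagents that add atoms: none
Why: Suzuki–Miyaura coupling of the alkenyl iodide goes with retention, so the vinyl group (future C3–C2) stays cis to C6.

Step 4
Reactants: 6 (2E)-3-{[(tert-butyldiphenylsilyl)oxy]methyl}penta-2,4-dien-1-ol
Product: 7 (2E)-3-{[(tert-butyldiphenylsilyl)oxy]methyl}penta-2,4-dien-1-yl acetate
Conditions: Ac2O, pyridine, DMAP (cat.), CH2Cl2, 0 °C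
Reagents that add atoms: acetic anhydride, CC(=O)OC(C)=O
Why: Acetylation masks the allylic alcohol so that only the primary alcohol made in step 5 is silylated in step 6.

Step 5
Reactants: 7 (2E)-3-{[(tert-butyldiphenylsilyl)oxy]methyl}penta-2,4-dien-1-yl acetate
Product: 9 (2E)-3-{[(tert-butyldiphenylsilyl)oxy]methyl}-5-hydroxypent-2-en-1-yl acetate, via B-alkyl-9-BBN adduct 8 (not isolated)
Conditions: 9-BBN, THF, 0 °C to rt; then NaBO3·4H2O, H2O, rt
Reagents that add atoms: sodium perborate, O[B-]1(O)OO[B-](O)(O)OO1.[Na+].[Na+]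
Why: Hydroboration–oxidation with bulky 9-BBN adds boron only to the end carbon of the monosubstituted alkene, and mild perborate oxidation spares the acetate and the trisubstituted alkene.

Step 6
Reactants: 9 (2E)-3-{[(tert-butyldiphenylsilyl)oxy]methyl}-5-hydroxypent-2-en-1-yl acetate
Product: 10 (2E)-5-[(tert-butyldimethylsilyl)oxy]-3-{[(tert-butyldiphenylsilyl)oxy]methyl}pent-2-en-1-yl acetate
Conditions: TBSCl, imidazole, CH2Cl2, 0 °C
Reagents that add atoms: tert-butyl(chloro)dimethylsilane, CC(C)(C)[Si](C)(C)Cl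
Why: Silyl ether formation on the only free hydroxyl gives a C2 oxygen that can later be unmasked in the presence of the TBDPS ether.

Step 7
Reactants: 10 (2E)-5-[(tert-butyldimethylsilyl)oxy]-3-{[(tert-butyldiphenylsilyl)oxy]methyl}pent-2-en-1-yl acetate
Product: 11 (2E)-5-[(tert-butyldimethylsilyl)oxy]-3-{[(tert-butyldiphenylsilyl)oxy]methyl}pent-2-en-1-ol
Conditions: K2CO3 (0.2 equiv), MeOH, 0 °C
Reagents that add atoms: none
Why: Base-catalysed transesterification with methanol removes the acetate while both silyl ethers survive.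

Step 8
Reactants: 11 (2E)-5-[(tert-butyldimethylsilyl)oxy]-3-{[(tert-butyldiphenylsilyl)oxy]methyl}pent-2-en-1-ol
Product: 12 (2E)-5-[(tert-butyldimethylsilyl)oxy]-3-{[(tert-butyldiphenylsilyl)oxy]methyl}pent-2-enal
Conditions: MnO2 (excess), CH2Cl2, rt
Reagents that add atoms: none
Why: MnO2 oxidises only the allylic alcohol and does not isomerise the fully β-substituted enal, giving the west fragment with C6 as aldehyde.

**East fragment**

Step 9
Reactants: 13 (2S)-but-3-ene-1,2-diol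
Product: 14 (4S)-4-ethenyl-2-(4-methoxyphenyl)-1,3-dioxolane
Conditions: 4-MeOC6H4CH(OMe)2, PPTS (cat.), CH2Cl2, rt
Reagents that add atoms: 4-methoxybenzaldehyde dimethyl acetal, COc1ccc(C(OC)OC)cc1
Why: Acid-catalysed transacetalisation gives the five-membered p-methoxybenzylidene acetal (both acetal epimers) without touching the C8 stereocentre taken from the chiral pool.

Step 10
Reactants: 14 (4S)-4-ethenyl-2-(4-methoxyphenyl)-1,3-dioxolane
Product: 15 (2S)-2-[(4-methoxybenzyl)oxy]but-3-en-1-ol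
Conditions: iBu2AlH, CH2Cl2, −78 to 0 °C
Reagents that add atoms: none
Why: Regioselective reductive acetal opening: aluminium binds the less hindered primary oxygen, so the PMB ether stays on the secondary oxygen and the primary alcohol is freed.

Step 11
Reactants: 15 (2S)-2-[(4-methoxybenzyl)oxy]but-3-en-1-ol
Product: 16 (2S)-2-[(4-methoxybenzyl)oxy]but-3-enal
Conditions: Dess–Martin periodinane, NaHCO3, CH2Cl2, 0 °C; used at once
Reagents that add atoms: none
Why: Buffered Dess–Martin oxidation gives the α-alkoxy aldehyde without base, which avoids epimerisation at C8 and migration of the alkene.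

Step 12
Reactants: 16 (2S)-2-[(4-methoxybenzyl)oxy]but-3-enal; 17 methyl propiolate
Product: 19 methyl (2E)-2-{(1S,2S)-1-hydroxy-2-[(4-methoxybenzyl)oxy]but-3-en-1-yl}-3-iodoprop-2-enoate, via Z-iodoacrylate isomer 18 (not isolated)
Conditions: MgI2, CH2Cl2, 0 °C; then I2 (5 mol%), visible light, rt
Reagents that add atoms: magnesium iodide, [Mg+2].[I-].[I-]
Why: In this iodo-aldol (halo Morita–Baylis–Hillman-type three-component coupling) iodide adds to the propiolate and the aldol takes place on the aldehyde chelated by magnesium through its PMB ether (Cram chelate), setting C9 syn to C8; iodine-radical equilibration then converts the kinetic Z iodide into the E isomer (iodine trans to the ester).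

Step 13
Reactants: 19 methyl (2E)-2-{(1S,2S)-1-hydroxy-2-[(4-methoxybenzyl)oxy]but-3-en-1-yl}-3-iodoprop-2-enoate; 20 2-(bromomethyl)prop-2-enoic acid
Product: 21 (1S,2S)-1-[(1E)-2-iodo-1-(methoxycarbonyl)ethenyl]-2-[(4-methoxybenzyl)oxy]but-3-en-1-yl 2-(bromomethyl)prop-2-enoate
Conditions: DCC, DMAP (5 mol%), CH2Cl2, 0 °C
Reagents that add atoms: none
Why: Steglich esterification acylates the hindered allylic alcohol under near-neutral conditions and brings in C11–C13 and the future lactone carbonyl C12.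

Step 14
Reactants: 21 (1S,2S)-1-[(1E)-2-iodo-1-(methoxycarbonyl)ethenyl]-2-[(4-methoxybenzyl)oxy]but-3-en-1-yl 2-(bromomethyl)prop-2-enoate
Product: 22 (1S,2S)-2-hydroxy-1-[(1E)-2-iodo-1-(methoxycarbonyl)ethenyl]but-3-en-1-yl 2-(bromomethyl)prop-2-enoate
Conditions: DDQ, CH2Cl2/pH 7 buffer, 0 °C to rt
Reagents that add atoms: none
Why: Oxidative PMB ether cleavage is neutral and leaves the alkenes, the allylic bromide and the alkenyl iodide intact.

Step 15
Reactants: 22 (1S,2S)-2-hydroxy-1-[(1E)-2-iodo-1-(methoxycarbonyl)ethenyl]but-3-en-1-yl 2-(bromomethyl)prop-2-enoate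
Product: 23 (1S,2S)-1-[(1E)-2-iodo-1-(methoxycarbonyl)ethenyl]-2-[(2-methylpropanoyl)oxy]but-3-en-1-yl 2-(bromomethyl)prop-2-enoate
Conditions: iPrCOCl, 2,6-lutidine, DMAP (5 mol%), CH2Cl2, 0 °C
Reagents that add atoms: 2-methylpropanoyl chloride, CC(C)C(Cl)=O
Why: Acylation of the freed C8 hydroxyl with a hindered base installs the target's isobutyrate before the ring is formed.

Step 16
Reactants: 23 (1S,2S)-1-[(1E)-2-iodo-1-(methoxycarbonyl)ethenyl]-2-[(2-methylpropanoyl)oxy]but-3-en-1-yl 2-(bromomethyl)prop-2-enoate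
Product: 24 methyl (2E)-2-{(2S,3S)-5-(bromomethyl)-3-[(2-methylpropanoyl)oxy]-6-oxo-3,6-dihydro-2H-pyran-2-yl}-3-iodoprop-2-enoate
Conditions: second-generation Grubbs catalyst (5 mol%), CH2Cl2, 40 °C, 5 mM
Reagents that add atoms: none
Why: Ring-closing metathesis of the vinyl group with the 2-(bromomethyl)acrylate gives the unsaturated six-membered lactone, which holds C8 cis to the lactone carbonyl; the trisubstituted iodoacrylate is inert.

**Fragment union and endgame**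

Step 17
Reactants: 12 (2E)-5-[(tert-butyldimethylsilyl)oxy]-3-{[(tert-butyldiphenylsilyl)oxy]methyl}pent-2-enal; 24 methyl (2E)-2-{(2S,3S)-5-(bromomethyl)-3-[(2-methylpropanoyl)oxy]-6-oxo-3,6-dihydro-2H-pyran-2-yl}-3-iodoprop-2-enoate
Product: 26 methyl (2E)-2-[(1S,2S)-2-{(2R,3S)-2-[(1E)-4-[(tert-butyldimethylsilyl)oxy]-2-{[(tert-butyldiphenylsilyl)oxy]methyl}but-1-en-1-yl]-4-methylidene-5-oxooxolan-3-yl}-1-hydroxy-2-[(2-methylpropanoyl)oxy]ethyl]-3-iodoprop-2-enoate, via six-membered-lactone adduct 25 (not isolated)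
Conditions: indium powder, THF/H2O (4:1), rt; then CSA (cat.), CH2Cl2, rt
Reagents that add atoms: none
Why: Indium Barbier allylation at the γ carbon (C7) through a closed chair transition state: the ring-fixed allyl geometry gives the anti adduct (6R), attack anti to the C8 isobutyrate and the C9 side chain (both on one face of the lactone) sets 7S, and acid then moves the acyl group from O9 to O6 because the trans five-membered lactone is the more stable one.

Step 18
Reactants: 26 (the C9 alcohol from step 17)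
Product: 27 methyl (2E)-2-[(1S,2S)-1-(acetyloxy)-2-{(2R,3S)-2-[(1E)-4-[(tert-butyldimethylsilyl)oxy]-2-{[(tert-butyldiphenylsilyl)oxy]methyl}but-1-en-1-yl]-4-methylidene-5-oxooxolan-3-yl}-2-[(2-methylpropanoyl)oxy]ethyl]-3-iodoprop-2-enoate
Conditions: Ac2O, pyridine, CH2Cl2, 0 °C to rt
Reagents that add atoms: acetic anhydride, CC(=O)OC(C)=O
Why: Prompt acetylation of the hydroxyl released at C9 installs the target's acetate before the neighbouring isobutyrate can migrate.

Step 19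
Reactants: 27 (the C9 acetate from step 18)
Product: 28 methyl (2E)-2-[(1S,2S)-1-(acetyloxy)-2-{(2R,3S)-2-[(1E)-2-{[(tert-butyldiphenylsilyl)oxy]methyl}-4-hydroxybut-1-en-1-yl]-4-methylidene-5-oxooxolan-3-yl}-2-[(2-methylpropanoyl)oxy]ethyl]-3-iodoprop-2-enoate
Conditions: CSA (10 mol%), MeOH/CH2Cl2 (1:1), 0 °C
Reagents that add atoms: none
Why: Acid-catalysed methanolysis cleaves the primary alkyl TBS ether much faster than the TBDPS ether and leaves the esters alone.

Step 20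
Reactants: 28 (the C2 primary alcohol from step 19)
Product: 29 methyl (2E)-2-[(1S,2S)-1-(acetyloxy)-2-{(2R,3S)-2-[(1E)-2-{[(tert-butyldiphenylsilyl)oxy]methyl}-4-oxobut-1-en-1-yl]-4-methylidene-5-oxooxolan-3-yl}-2-[(2-methylpropanoyl)oxy]ethyl]-3-iodoprop-2-enoate
Conditions: Dess–Martin periodinane, NaHCO3, CH2Cl2, 0 °C; used crude
Reagents that add atoms: none
Why: Buffered Dess–Martin oxidation gives the β,γ-unsaturated aldehyde without moving the C4=C5 alkene into conjugation.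

Step 21
Reactants: 29 (the iodo aldehyde from step 20)
Product: 30 methyl (1(10)E,4E,2S,6R,7S,8S,9S)-9-acetoxy-15-[(tert-butyldiphenylsilyl)oxy]-2-hydroxy-8-[(2-methylpropanoyl)oxy]germacra-1(10),4,11(13)-trien-12,6-olid-14-oate
Conditions: CrCl2 (10 equiv), NiCl2 (2 mol%), DMSO/THF (3:1), rt, 2 mM, slow addition
Reagents that add atoms: none
Why: Intramolecular Nozaki–Hiyama–Kishi coupling: nickel-catalysed activation of the E iodide, transfer to chromium with retention (C2 ends cis to C9) and addition to the aldehyde at high dilution close the ten-membered ring; the 2S carbinol is the outcome expected for addition to the outer face of the aldehyde in the lactone-constrained transition state, but this is not secured by precedent.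

Step 22
Reactants: 30 (the macrocyclic TBDPS ether from step 21)
Product: 31 methyl (1(10)E,4E,2S,6R,7S,8S,9S)-9-acetoxy-2,15-dihydroxy-8-[(2-methylpropanoyl)oxy]germacra-1(10),4,11(13)-trien-12,6-olid-14-oate (CNP0301018.3)
Conditions: HF·pyridine, pyridine, THF, 0 °C to rt
Reagents that add atoms: none
Why: Buffered fluoride desilylation removes the last silyl ether without touching the three esters, the α-methylene lactone or the allylic alcohol.

**Compound list**
1 | but-2-yne-1,4-diol | OCC#CCO | starting material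
2 | 4-[(tert-butyldiphenylsilyl)oxy]but-2-yn-1-ol | OCC#CCO[Si](c1ccccc1)(c1ccccc1)C(C)(C)C | intermediate
3 | sodium 3-{[(tert-butyldiphenylsilyl)oxy]methyl}-2,2-bis(2-methoxyethoxy)-2,5-dihydro-1,2-oxaluminol-2-uide (cyclic alkenylalanate) | COCCO[Al-]1(OCCOC)OCC=C1CO[Si](c2ccccc2)(c2ccccc2)C(C)(C)C.[Na+] | intermediate
4 | (2Z)-4-[(tert-butyldiphenylsilyl)oxy]-3-iodobut-2-en-1-ol | OC/C=C(/CO[Si](c1ccccc1)(c1ccccc1)C(C)(C)C)I | intermediate
5 | potassium vinyltrifluoroborate | C=C[B-](F)(F)F.[K+] | starting material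
6 | (2E)-3-{[(tert-butyldiphenylsilyl)oxy]methyl}penta-2,4-dien-1-ol | OC/C=C(/CO[Si](c1ccccc1)(c1ccccc1)C(C)(C)C)C=C | intermediate
7 | (2E)-3-{[(tert-butyldiphenylsilyl)oxy]methyl}penta-2,4-dien-1-yl acetate | CC(=O)OC/C=C(/CO[Si](c1ccccc1)(c1ccccc1)C(C)(C)C)C=C | intermediate
8 | (2E)-5-(9-borabicyclo[3.3.1]nonan-9-yl)-3-{[(tert-butyldiphenylsilyl)oxy]methyl}pent-2-en-1-yl acetate | CC(=O)OC/C=C(/CO[Si](c1ccccc1)(c1ccccc1)C(C)(C)C)CCB1C2CCCC1CCC2 | intermediate
9 | (2E)-3-{[(tert-butyldiphenylsilyl)oxy]methyl}-5-hydroxypent-2-en-1-yl acetate | CC(=O)OC/C=C(/CO[Si](c1ccccc1)(c1ccccc1)C(C)(C)C)CCO | intermediate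
10 | (2E)-5-[(tert-butyldimethylsilyl)oxy]-3-{[(tert-butyldiphenylsilyl)oxy]methyl}pent-2-en-1-yl acetate | CC(=O)OC/C=C(/CO[Si](c1ccccc1)(c1ccccc1)C(C)(C)C)CCO[Si](C)(C)C(C)(C)C | intermediate
11 | (2E)-5-[(tert-butyldimethylsilyl)oxy]-3-{[(tert-butyldiphenylsilyl)oxy]methyl}pent-2-en-1-ol | OC/C=C(/CO[Si](c1ccccc1)(c1ccccc1)C(C)(C)C)CCO[Si](C)(C)C(C)(C)C | intermediate
12 | (2E)-5-[(tert-butyldimethylsilyl)oxy]-3-{[(tert-butyldiphenylsilyl)oxy]methyl}pent-2-enal (west fragment) | O=C/C=C(/CO[Si](c1ccccc1)(c1ccccc1)C(C)(C)C)CCO[Si](C)(C)C(C)(C)C | intermediate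
13 | (2S)-but-3-ene-1,2-diol | C=C[C@H](O)CO | starting material
14 | (4S)-4-ethenyl-2-(4-methoxyphenyl)-1,3-dioxolane (both acetal epimers) | C=C[C@H]1COC(c2ccc(OC)cc2)O1 | intermediate
15 | (2S)-2-[(4-methoxybenzyl)oxy]but-3-en-1-ol | C=C[C@H](OCc1ccc(OC)cc1)CO | intermediate
16 | (2S)-2-[(4-methoxybenzyl)oxy]but-3-enal | C=C[C@H](OCc1ccc(OC)cc1)C=O | intermediate
17 | methyl propiolate (methyl prop-2-ynoate) | C#CC(=O)OC | starting material
18 | methyl (2Z)-2-{(1S,2S)-1-hydroxy-2-[(4-methoxybenzyl)oxy]but-3-en-1-yl}-3-iodoprop-2-enoate | C=C[C@H](OCc1ccc(OC)cc1)[C@@H](O)/C(=C/I)C(=O)OC | intermediate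
19 | methyl (2E)-2-{(1S,2S)-1-hydroxy-2-[(4-methoxybenzyl)oxy]but-3-en-1-yl}-3-iodoprop-2-enoate | C=C[C@H](OCc1ccc(OC)cc1)[C@@H](O)/C(=C\I)C(=O)OC | intermediate
20 | 2-(bromomethyl)prop-2-enoic acid | C=C(CBr)C(=O)O | starting material
21 | (1S,2S)-1-[(1E)-2-iodo-1-(methoxycarbonyl)ethenyl]-2-[(4-methoxybenzyl)oxy]but-3-en-1-yl 2-(bromomethyl)prop-2-enoate | C=C[C@H](OCc1ccc(OC)cc1)[C@@H](OC(=O)C(=C)CBr)/C(=C\I)C(=O)OC | intermediate
22 | (1S,2S)-2-hydroxy-1-[(1E)-2-iodo-1-(methoxycarbonyl)ethenyl]but-3-en-1-yl 2-(bromomethyl)prop-2-enoate | C=C[C@H](O)[C@@H](OC(=O)C(=C)CBr)/C(=C\I)C(=O)OC | intermediate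
23 | (1S,2S)-1-[(1E)-2-iodo-1-(methoxycarbonyl)ethenyl]-2-[(2-methylpropanoyl)oxy]but-3-en-1-yl 2-(bromomethyl)prop-2-enoate | C=C[C@H](OC(=O)C(C)C)[C@@H](OC(=O)C(=C)CBr)/C(=C\I)C(=O)OC | intermediate
24 | methyl (2E)-2-{(2S,3S)-5-(bromomethyl)-3-[(2-methylpropanoyl)oxy]-6-oxo-3,6-dihydro-2H-pyran-2-yl}-3-iodoprop-2-enoate (east fragment) | BrCC1=C[C@H](OC(=O)C(C)C)[C@H](/C(=C\I)C(=O)OC)OC1=O | intermediate
25 | methyl (2E)-2-{(2S,3S,4S)-4-[(1R,2E)-5-[(tert-butyldimethylsilyl)oxy]-3-{[(tert-butyldiphenylsilyl)oxy]methyl}-1-hydroxypent-2-en-1-yl]-5-methylidene-3-[(2-methylpropanoyl)oxy]-6-oxooxan-2-yl}-3-iodoprop-2-enoate | C=C1C(=O)O[C@@H](/C(=C\I)C(=O)OC)[C@@H](OC(=O)C(C)C)[C@@H]1[C@H](O)/C=C(/CO[Si](c2ccccc2)(c2ccccc2)C(C)(C)C)CCO[Si](C)(C)C(C)(C)C | intermediate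
26 | methyl (2E)-2-[(1S,2S)-2-{(2R,3S)-2-[(1E)-4-[(tert-butyldimethylsilyl)oxy]-2-{[(tert-butyldiphenylsilyl)oxy]methyl}but-1-en-1-yl]-4-methylidene-5-oxooxolan-3-yl}-1-hydroxy-2-[(2-methylpropanoyl)oxy]ethyl]-3-iodoprop-2-enoate | C=C1C(=O)O[C@H](/C=C(/CO[Si](c2ccccc2)(c2ccccc2)C(C)(C)C)CCO[Si](C)(C)C(C)(C)C)[C@H]1[C@H](OC(=O)C(C)C)[C@@H](O)/C(=C\I)C(=O)OC | intermediate
27 | methyl (2E)-2-[(1S,2S)-1-(acetyloxy)-2-{(2R,3S)-2-[(1E)-4-[(tert-butyldimethylsilyl)oxy]-2-{[(tert-butyldiphenylsilyl)oxy]methyl}but-1-en-1-yl]-4-methylidene-5-oxooxolan-3-yl}-2-[(2-methylpropanoyl)oxy]ethyl]-3-iodoprop-2-enoate | C=C1C(=O)O[C@H](/C=C(/CO[Si](c2ccccc2)(c2ccccc2)C(C)(C)C)CCO[Si](C)(C)C(C)(C)C)[C@H]1[C@H](OC(=O)C(C)C)[C@@H](OC(C)=O)/C(=C\I)C(=O)OC | intermediate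
28 | methyl (2E)-2-[(1S,2S)-1-(acetyloxy)-2-{(2R,3S)-2-[(1E)-2-{[(tert-butyldiphenylsilyl)oxy]methyl}-4-hydroxybut-1-en-1-yl]-4-methylidene-5-oxooxolan-3-yl}-2-[(2-methylpropanoyl)oxy]ethyl]-3-iodoprop-2-enoate | C=C1C(=O)O[C@H](/C=C(/CO[Si](c2ccccc2)(c2ccccc2)C(C)(C)C)CCO)[C@H]1[C@H](OC(=O)C(C)C)[C@@H](OC(C)=O)/C(=C\I)C(=O)OC | intermediate
29 | methyl (2E)-2-[(1S,2S)-1-(acetyloxy)-2-{(2R,3S)-2-[(1E)-2-{[(tert-butyldiphenylsilyl)oxy]methyl}-4-oxobut-1-en-1-yl]-4-methylidene-5-oxooxolan-3-yl}-2-[(2-methylpropanoyl)oxy]ethyl]-3-iodoprop-2-enoate | C=C1C(=O)O[C@H](/C=C(/CO[Si](c2ccccc2)(c2ccccc2)C(C)(C)C)CC=O)[C@H]1[C@H](OC(=O)C(C)C)[C@@H](OC(C)=O)/C(=C\I)C(=O)OC | intermediate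
30 | methyl (1(10)E,4E,2S,6R,7S,8S,9S)-9-acetoxy-15-[(tert-butyldiphenylsilyl)oxy]-2-hydroxy-8-[(2-methylpropanoyl)oxy]germacra-1(10),4,11(13)-trien-12,6-olid-14-oate | C=C1C(=O)O[C@@H]2/C=C(/CO[Si](c3ccccc3)(c3ccccc3)C(C)(C)C)C[C@H](O)/C=C(/C(=O)OC)[C@H](OC(C)=O)[C@@H](OC(=O)C(C)C)[C@@H]12 | intermediate
31 | methyl (1(10)E,4E,2S,6R,7S,8S,9S)-9-acetoxy-2,15-dihydroxy-8-[(2-methylpropanoyl)oxy]germacra-1(10),4,11(13)-trien-12,6-olid-14-oate (CNP0301018.3) | C=C1C(=O)O[C@@H]2/C=C(/CO)C[C@H](O)/C=C(/C(=O)OC)[C@H](OC(C)=O)[C@@H](OC(=O)C(C)C)[C@@H]12 | target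

**Step count**
Total: 22 steps. Longest linear sequence: 14 steps (steps 9–16 then 17–22; the west branch, steps 1–8 then 17–22, is equally long).

**Three steps most likely to fail**

Step 12. Weak points are the E geometry of the iodide (the kinetic iodo-aldol product is Z, and the equilibration to E is argued by analogy to simpler β-halo acrylates), the syn selectivity, and the labile aldehyde and PMB ether under MgI2.

Step 17. The facial selectivity at C7 is well supported by the ring, but the anti selectivity at C6 and the clean lactone migration are not guaranteed. The fallback sets out from 12 and 24 and returns at 25, which goes on to 26 as in the route. If the indium coupling gives mainly the C6 epimer, methyl (2E)-2-{(2S,3S,4S)-4-[(1S,2E)-5-[(tert-butyldimethylsilyl)oxy]-3-{[(tert-butyldiphenylsilyl)oxy]methyl}-1-hydroxypent-2-en-1-yl]-5-methylidene-3-[(2-methylpropanoyl)oxy]-6-oxooxan-2-yl}-3-iodoprop-2-enoate F1, the crude adduct is kept away from acid. It is oxidised with Dess–Martin periodinane to the dienone methyl (2E)-2-{(2S,3S,4R)-4-[(2E)-5-[(tert-butyldimethylsilyl)oxy]-3-{[(tert-butyldiphenylsilyl)oxy]methyl}pent-2-enoyl]-5-methylidene-3-[(2-methylpropanoyl)oxy]-6-oxooxan-2-yl}-3-iodoprop-2-enoate F2. The ketone is then reduced under reagent control with (R)-2-methyl-CBS-oxazaborolidine and catecholborane at −78 °C (alkenyl as the large group) to 25. The C6 configuration is thus set by reduction instead of by the allylation.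

Step 21. Ring closure to a ten-membered ring and the configuration at C2 are both uncertain. The fallback sets out from 29 and returns at 30. If the chromium cyclisation gives the C2 epimer methyl (1(10)E,4E,2R,6R,7S,8S,9S)-9-acetoxy-15-[(tert-butyldiphenylsilyl)oxy]-2-hydroxy-8-[(2-methylpropanoyl)oxy]germacra-1(10),4,11(13)-trien-12,6-olid-14-oate F3, or a mixture, it is oxidised with Dess–Martin periodinane to the macrocyclic enone methyl (1(10)E,4E,6R,7S,8S,9S)-9-acetoxy-15-[(tert-butyldiphenylsilyl)oxy]-8-[(2-methylpropanoyl)oxy]-2-oxogermacra-1(10),4,11(13)-trien-12,6-olid-14-oate F4. F4 is reduced with (R)-2-methyl-CBS-oxazaborolidine and BH3·SMe2 at −40 °C to the 2S alcohol 30.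

**Further compounds**
F1 | step 17 | methyl (2E)-2-{(2S,3S,4S)-4-[(1S,2E)-5-[(tert-butyldimethylsilyl)oxy]-3-{[(tert-butyldiphenylsilyl)oxy]methyl}-1-hydroxypent-2-en-1-yl]-5-methylidene-3-[(2-methylpropanoyl)oxy]-6-oxooxan-2-yl}-3-iodoprop-2-enoate | C=C1C(=O)O[C@@H](/C(=C\I)C(=O)OC)[C@@H](OC(=O)C(C)C)[C@@H]1[C@@H](O)/C=C(/CO[Si](c2ccccc2)(c2ccccc2)C(C)(C)C)CCO[Si](C)(C)C(C)(C)C
F2 | step 17 | methyl (2E)-2-{(2S,3S,4R)-4-[(2E)-5-[(tert-butyldimethylsilyl)oxy]-3-{[(tert-butyldiphenylsilyl)oxy]methyl}pent-2-enoyl]-5-methylidene-3-[(2-methylpropanoyl)oxy]-6-oxooxan-2-yl}-3-iodoprop-2-enoate | C=C1C(=O)O[C@@H](/C(=C\I)C(=O)OC)[C@@H](OC(=O)C(C)C)[C@@H]1C(=O)/C=C(/CO[Si](c2ccccc2)(c2ccccc2)C(C)(C)C)CCO[Si](C)(C)C(C)(C)C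
F3 | step 21 | methyl (1(10)E,4E,2R,6R,7S,8S,9S)-9-acetoxy-15-[(tert-butyldiphenylsilyl)oxy]-2-hydroxy-8-[(2-methylpropanoyl)oxy]germacra-1(10),4,11(13)-trien-12,6-olid-14-oate | C=C1C(=O)O[C@@H]2/C=C(/CO[Si](c3ccccc3)(c3ccccc3)C(C)(C)C)C[C@@H](O)/C=C(/C(=O)OC)[C@H](OC(C)=O)[C@@H](OC(=O)C(C)C)[C@@H]12
F4 | step 21 | methyl (1(10)E,4E,6R,7S,8S,9S)-9-acetoxy-15-[(tert-butyldiphenylsilyl)oxy]-8-[(2-methylpropanoyl)oxy]-2-oxogermacra-1(10),4,11(13)-trien-12,6-olid-14-oate | C=C1C(=O)O[C@@H]2/C=C(/CO[Si](c3ccccc3)(c3ccccc3)C(C)(C)C)CC(=O)/C=C(/C(=O)OC)[C@H](OC(C)=O)[C@@H](OC(=O)C(C)C)[C@@H]12
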